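Assumption: (S)-(+)-terpinen-4-ol, the main alcohol of tea-tree oil, is bought as the single enantiomer. Daucane numbering is used throughout: C1 is the quaternary ring-fusion carbon, C4 the tertiary carbinol, C5 the ring-fusion CH, C6 the ester carbinol, and C8=C9 the ring alkene.

## Retrosynthetic overview
1. The C6–O ester comes from a final acylation of jaeschkeanadiol. The C6 carbinol comes from an OH-directed reduction of the 6-ketone.
2. The seven-membered ring is formed last, by RCM (C8=C9) between a C1-allyl group and a C6 methallyl ketone.
3. The five-membered ring comes from forming the C1–C5 bond by photochemical Wolff contraction of a six-membered α-diazo-β-hydroxy ketone. The C4–OH traps the ketene as a fused β-lactone, which fixes C5.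
4. The C1 quaternary centre comes from axial allylation of the enolate released by reductive opening of 2-oxo-1,4-cineole.
5. The C4 carbinol is bought in (S)-terpinen-4-ol and controls every other centre. Ring order: bought cyclohexene, then cyclopentane, then cycloheptene.

## Route

**Step 1**
Reactants: 1 (S)-(+)-terpinen-4-ol; 2 tert-butyl hydroperoxide
Product: 3 (1R,2S,4S)-2-exo-hydroxy-1,4-cineole
Conditions: VO(acac)2 (1 mol %), 2, CH2Cl2, rt; then p-TsOH (cat.), rt, one pot
Reagents that add atoms: tert-butyl hydroperoxide, CC(C)(C)OO
Why: Hydroxyl-directed vanadium epoxidation places the epoxide syn to the C4–OH, and acid then drives SN1-type opening at the tertiary carbon by that same OH (the cinmethylin process sequence), so both new centres follow from the bought carbinol.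

**Step 2**
Reactants: 3
Product: 4 (1R,4S)-1-methyl-4-isopropyl-7-oxabicyclo[2.2.1]heptan-2-one
Conditions: Dess–Martin periodinane, NaHCO3, CH2Cl2, rt
Reagents that add atoms: none
Why: This is a plain secondary-alcohol oxidation, and the only other functional group is an inert bridging ether.

**Step 3**
Reactants: 4; 5 allyl bromide
Product: 6 (2R,5S)-2-allyl-5-hydroxy-5-isopropyl-2-methylcyclohexanone (allyl trans to OH, cis to i-Pr)
Conditions: Li (2.1 equiv), NH3(l)/THF, −78 °C; isoprene to discharge excess Li; 5 (3 equiv), −78 → −33 °C; NH4Cl
Reagents that add atoms: allyl bromide, C=CCBr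
Why: Dissolving-metal cleavage of the α-alkoxy ketone C–O bond gives the tetrasubstituted enolate regiospecifically (Stork-type reductive alkylation), and chair-like axial alkylation of the half-chair (i-Pr equatorial, OLi axial) puts the allyl on the face opposite the alkoxide, which sets C1.

**Step 4**
Reactants: 6; 7 methanesulfonyl azide
Product: 8 (3R,6R)-6-allyl-2-diazo-3-hydroxy-3-isopropyl-6-methylcyclohexanone
Conditions: LiHMDS (2.3 equiv), THF, −78 °C; CF3CO2CH2CF3; then 7, Et3N, H2O (1 equiv), MeCN, rt
Reagents that add atoms: methanesulfonyl azide, CS(=O)(=O)N=[N+]=[N-]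
Why: Danheiser detrifluoroacetylative diazo transfer works here because only one α-position is enolisable, and the aldolate dianion at −78 °C can undergo neither retro-aldol cleavage nor E1cB elimination.

**Step 5 (key step)**
Reactants: 8
Product: 9 (1R,2R,5R)-2-allyl-5-isopropyl-2-methyl-6-oxabicyclo[3.2.0]heptan-7-one, a cis-fused β-lactone
Conditions: hν (365 nm LED), DMAP (10 mol %), dry PhMe (5 mM), 0 °C → rt
Reagents that add atoms: none
Why: Proposed new method: photo-Wolff ring contraction with intramolecular β-lactonisation of the hydroxy-ketene. The s-Z-locked cyclic diazoketone loses N2 with concerted 1,2-shift of the quaternary carbon (retention), forming the C1–C5 bond. The doubly neopentyl ketene cannot dimerise and has no external nucleophile, so the adjacent C4–OH adds to it (directly or through the reversible DMAP acylpyridinium enolate). Because only a cis 4/5 fusion can exist, C5 is protonated from the α face and ends with H anti to OH. The equatorial i-Pr is misaligned for a competing 1,2-alkyl shift. Closest known reactions are the photo-Wolff contraction of 2-diazocyclohexanones with external nucleophiles and nucleophile-catalysed aldol-lactonisation to cyclopentane-fused β-lactones.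

**Step 6**
Reactants: 9; 10 2-methylallylmagnesium chloride
Product: 11 1-[(1R,2R,5R)-5-allyl-2-hydroxy-2-isopropyl-5-methylcyclopentyl]-3-methylbut-3-en-1-one
Conditions: MeNH(OMe)·HCl, i-PrMgCl, THF, −20 °C; then 10 (3 equiv), −20 → 0 °C; cold aq NH4Cl, one pot
Reagents that add atoms: 2-methylallylmagnesium chloride, CC(=C)C[Mg]Cl
Why: Strain-driven acyl-O aminolysis gives the Weinreb amide in situ, and its chelated tetrahedral adduct with the Grignard reagent (Weinreb ketone synthesis) stops over-addition and releases the base-sensitive β-hydroxy-β,γ-enone only at the quench, leaving C5 untouched.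

**Step 7**
Reactants: 11
Product: 12 (3R,3aR,8aR)-3-hydroxy-3-isopropyl-6,8a-dimethyl-1,2,3,3a,8,8a-hexahydroazulen-4(5H)-one (trans-fused)
Conditions: Hoveyda–Grubbs II (5 mol %), 1,4-benzoquinone (10 mol %), CH2Cl2 (3 mM), 40 °C
Reagents that add atoms: none
Why: Ring-closing metathesis of a monosubstituted with a 1,1-disubstituted alkene gives the Z-trisubstituted C8=C9 cycloheptene at exactly the required position, and benzoquinone suppresses Ru–H migration into conjugation.

**Step 8**
Reactants: 12
Product: 13 jaeschkeanadiol, (3R,3aS,4S,8aR)-3-isopropyl-6,8a-dimethyl-1,2,3a,4,5,8-hexahydroazulene-3,4-diol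
Conditions: Me4NBH(OAc)3, MeCN/AcOH (1:1), −20 °C
Reagents that add atoms: none
Why: In this Evans–Saksena directed reduction the borohydride bound to the pseudo-axial 4β-OH can reach only the β face of the ring ketone (the ring cannot rotate the α face toward it), which gives the 6α-OH (6S).

**Step 9**
Reactants: 13; 14 4-methoxybenzoyl chloride
Product: 15 fertidin (target)
Conditions: 14 (1.3 equiv), DMAP, Et3N, CH2Cl2, rt
Reagents that add atoms: 4-methoxybenzoyl chloride, COc1ccc(cc1)C(Cl)=O
Why: DMAP-catalysed acylation takes the secondary C6–OH and leaves the hindered tertiary C4–OH free, as is standard for ferutinin-type esters of jaeschkeanadiol.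

## Compound list
1 | (S)-(+)-terpinen-4-ol | CC1=CC[C@](O)(C(C)C)CC1 | starting material
2 | tert-butyl hydroperoxide | CC(C)(C)OO | starting material
3 | (1R,2S,4S)-2-exo-hydroxy-1,4-cineole | C[C@]12CC[C@@](O1)(C(C)C)C[C@@H]2O | intermediate
4 | (1R,4S)-2-oxo-1,4-cineole | C[C@]12CC[C@@](O1)(C(C)C)CC2=O | intermediate
5 | allyl bromide | C=CCBr | starting material
6 | (2R,5S)-2-allyl-5-hydroxy-5-isopropyl-2-methylcyclohexanone | C=CC[C@@]1(C)CC[C@@](O)(C(C)C)CC1=O | intermediate
7 | methanesulfonyl azide | CS(=O)(=O)N=[N+]=[N-] | starting material
8 | (3R,6R)-6-allyl-2-diazo-3-hydroxy-3-isopropyl-6-methylcyclohexanone | C=CC[C@@]1(C)CC[C@@](O)(C(C)C)C(=[N+]=[N-])C1=O | intermediate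
9 | (1R,2R,5R)-2-allyl-5-isopropyl-2-methyl-6-oxabicyclo[3.2.0]heptan-7-one | C=CC[C@@]1(C)CC[C@]2(C(C)C)OC(=O)[C@H]12 | intermediate
10 | 2-methylallylmagnesium chloride | CC(=C)C[Mg]Cl | starting material
11 | 1-[(1R,2R,5R)-5-allyl-2-hydroxy-2-isopropyl-5-methylcyclopentyl]-3-methylbut-3-en-1-one | C=CC[C@@]1(C)CC[C@@](O)(C(C)C)[C@@H]1C(=O)CC(C)=C | intermediate
12 | (3R,3aR,8aR)-3-hydroxy-3-isopropyl-6,8a-dimethyl-1,2,3,3a,8,8a-hexahydroazulen-4(5H)-one | CC1=CC[C@@]2(C)CC[C@@](O)(C(C)C)[C@@H]2C(=O)C1 | intermediate
13 | jaeschkeanadiol | O[C@H]1CC(C)=CC[C@@]2(C)CC[C@@](O)(C(C)C)[C@H]12 | intermediate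
14 | 4-methoxybenzoyl chloride | COc1ccc(cc1)C(Cl)=O | starting material
15 | fertidin | COc1ccc(C(=O)O[C@H]2CC(C)=CC[C@@]3(C)CC[C@@](O)(C(C)C)[C@H]23)cc1 | target

## Summary
Total steps: 9. Longest linear sequence: 9.

Steps most likely to fail:
- **Step 5 (new tandem photo-Wolff/β-lactonisation).** The risks are slow four-membered ring closure, intermolecular esterification, and 1,2-shift chemistry of the carbene. Fallback (known chemistry): run the classical photo-Wolff contraction of 8 in THF/H2O to the ring-contracted β-hydroxy acids. Then carry out a separate Adam lactonisation (PhSO2Cl, pyridine), which only the cis-hydroxy acid can undergo, and recycle the trans acid by epimerisation of its ester.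
- **Step 3 (reductive opening and quaternary allylation).** The risks are over-reduction, proton transfer, and modest diastereoselectivity. Fallback: trap the reductively generated enolate with allyl chloroformate to give the allyl enol carbonate. Then form the C1–allyl bond by Pd(PPh3)4-catalysed Tsuji decarboxylative allylation, with no free enolate or alkyl halide involved.
- **Step 7 (RCM on the β,γ-unsaturated β-hydroxy ketone).** The risks are alkene migration into conjugation and sluggish trans-fused closure. Fallback: close the ring at the alcohol oxidation level instead.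
  - Reduce 9 with LiAlH4 to the diol.
  - Oxidise the primary OH with TEMPO/PhI(OAc)2 to the β-hydroxy aldehyde.
  - Add 10 under internal magnesium-alkoxide chelation, where attack anti to the angular methyl gives 6S.
  - Acylate with 14 and run the RCM last on the non-enolisable anisate.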